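Time came first: the meeting held the flask's readings up to 120 s and was asked about 4.0 min.

| setting | winter | flask |
|---|---|---|
| starting material | 0.80 M | 0.80 M |
| second substrate | 0.80 M | 0.800 M |
| partner | 1.2 M | 1.20 M |
| protic impurity | 0.040 M | 0.0400 M |
| free catalyst | 120 mM | 120 mM |
| remark | the very flask that is asked about, followed so far |  |
| time |  | 4.0 min |

winter run (percent of the starting material charged)

| time / s | catalyst intermediate A / % | uncatalysed product / % | target / % | starting material / % |
|---|---|---|---|---|
| 15.0 | 1.4 | 16.0 | 3.7 | 79.0 |
| 40.0 | 1.1 | 30.8 | 6.4 | 61.3 |
| 80.0 | 0.7 | 42.9 | 8.4 | 47.9 |
| 120 | 1.1 | 48.1 | 9.2 | 41.8 |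

(readings scatter by 0.3 percentage points)

- the earlier runs were read with a standard deviation of 0.3 percentage points
- steps that have been proposed: starting material + free catalyst <-> catalyst intermediate A; partner + catalyst intermediate A -> free catalyst + target; second substrate + free catalyst <-> catalyst intermediate B; partner + catalyst intermediate B -> free catalyst + second product; starting material + partner -> uncatalysed product; partner + protic impurity -> quenched reagent

- the species that holds most of what was charged as starting material, at 4.0 min (starting material / uncatalysed product / target / catalyst intermediate A)
- the largest share itself, whichever of these holds it, in percent of the starting material charged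

The chemist noted that catalyst intermediate A read 1.4% at the first reading and 1.1% at the last. She treated the binding of starting material to free catalyst as balanced. Then [catalyst intermediate A] follows [starting material][free catalyst]. Partner turns that intermediate into target, and partner also attacks starting material directly, giving uncatalysed product. In the ratio of these two rates, [partner] and [starting material] cancel, so the ratio varies inversely with [free catalyst].

The analyst named it the split: uncatalysed product made per target made, a selectivity factor. He read it at 120 s as 5.23. If [free catalyst] holds, 83.9% of the two products is uncatalysed product.

The chair reckoned the total. The two products gained 14 percentage points from 40.0 s to 80.0 s, then 6 points over the next equal interval, a ratio of 0.426. Continuing that shrinkage to 4.0 min gives 61.4% in products. The split puts 51.5% in uncatalysed product, which is more than the 37.7% the chair reckoned as starting material.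

The forecast named uncatalysed product at 53%, a little above the chair's figure, and said it “should stay ahead”.

The flask gives uncatalysed product at 52.9%, with starting material at 36.2% and target at 10.3%.

    starting material + free catalyst ⇌ catalyst intermediate A (K = 0.410 M⁻¹, k = 11.8 M⁻¹ s⁻¹)
    partner + catalyst intermediate A → free catalyst + target (k = 0.0982 M⁻¹ s⁻¹)
    second substrate + free catalyst ⇌ catalyst intermediate B (K = 81.6 M⁻¹, k = 0.201 M⁻¹ s⁻¹)
    partner + catalyst intermediate B → free catalyst + second product (k = 0.152 M⁻¹ s⁻¹)
    starting material + partner → uncatalysed product (k = 0.0115 M⁻¹ s⁻¹)
    partner + protic impurity → quenched reagent (k = 0.220 M⁻¹ s⁻¹)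

By 2.00 min in this flask, protic impurity stood at 0% and partner had fallen to 16.2% of its charge, while starting material reached 41.6%. By 4.00 min, second product had risen from 0.505 M to 0.622 M, catalyst intermediate B held 66.7% of the catalyst, and partner stood at 2.65%. The split here ended at 5.12. A neighbour flask has a quarter of the catalyst charge, and 28.4% of it is free against 29.7% here. Scaling by charge gives 20.9, and that flask's split stands at 22.3.

(The runs were computed for an exercise, noise included.)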